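Thursday's run fed 0.27 M of first end groups into 0.36 M of second end groups. On average its columns read links 2.97%, rings 77.5% and isomer of the product 9.43%, together 89.9%. Wednesday's run, with 0.72 M of second end groups, sums to 98.5% at 20.0 d.

| setting | Monday's | Thursday's | Wednesday's | flask |
|---|---|---|---|---|
| first end groups | 0.18 M (fed, over 4.0 h) | 0.27 M (fed, over 4.0 h) | 0.36 M (fed, over 4.0 h) | 0.36 M (fed, over 4.0 h) |
| second end groups | 0.36 M | 0.36 M | 0.72 M | 0.360 M |
| remark | run made earlier | run made earlier | run made earlier |  |
| time |  |  |  | 15 d |

| run | time / d | links / % | rings / % | isomer of the product / % |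
|---|---|---|---|---|
| Monday's | 1.04 | 6.3 | 83.7 | 7.8 |
| Monday's | 3.00 | 3.8 | 85.4 | 12.7 |
| Monday's | 5.00 | 2.2 | 85.2 | 13.0 |
| Monday's | 8.00 | 2.3 | 84.3 | 13.5 |
| Monday's | 10.0 | 3.2 | 84.6 | 13.0 |
| Monday's | 15.0 | 3.4 | 82.6 | 12.0 |
| Monday's | 20.0 | 2.7 | 82.1 | 13.4 |
| Thursday's | 2.50 | 3.3 | 79.2 | 9.5 |
| Thursday's | 5.00 | 2.7 | 76.5 | 9.2 |
| Thursday's | 8.00 | 4.6 | 75.8 | 9.7 |
| Thursday's | 10.0 | 4.4 | 77.4 | 9.9 |
| Thursday's | 12.0 | 2.4 | 76.6 | 9.9 |
| Thursday's | 15.0 | 2.9 | 79.3 | 9.6 |
| Thursday's | 20.0 | 0.5 | 77.5 | 8.2 |
| Wednesday's | 1.25 | 11.1 | 72.9 | 15.7 |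
| Wednesday's | 2.50 | 8.5 | 72.1 | 19.0 |
| Wednesday's | 5.00 | 7.3 | 71.8 | 20.6 |
| Wednesday's | 10.0 | 5.2 | 74.1 | 20.4 |
| Wednesday's | 20.0 | 5.2 | 72.3 | 21.0 |

(readings scatter by 1 percentage point)

1. how much links there is at 15 d, in percent of the first end groups charged
2. how much rings there is at 15 d, in percent of the first end groups charged
3. how much isomer of the product there is at 15 d, in percent of the first end groups charged



Thursday's sum holds steady from 2.50 d, so we read the shortfall as first end groups that found no partner, with second end groups as limiting reagent. Then 0.36 M of them paid for 0.243 M converted, one for one, and the rest went elsewhere. Let w be the second end groups lost elsewhere per first end group converted: Thursday gives 0.484. Carried unchanged, that converts 67.4% of the flask's charge.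

That is the weak link. Since w divides one total by another, read once the sum has stopped moving, the time of reading drops out; the dosing time does not, but Thursday's run and the flask both feed over 4.0 h. If the waste follows second end groups and conversion follows first end groups, then at equal second charge w falls as the first charge rises. So we carry the waste constant W, w times the first charge, 0.131 M. The flask then has w = 0.363, and 0.264 M converts, 73.4% of its charge.

Links plus isomer per ring, s, read 0.160 on Thursday and 0.362 on Wednesday. We keep Thursday's value, the second charge being equal. Dividing by 1 + s gives rings 63.3%, and Thursday's isomer-to-links ratio of 3.17 splits the remainder into links 2.43% and isomer 7.67%.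

The forecast says links 5.5%, rings 66%, isomer 7%, and reads the shortfall differently from us: “an unmeasured species, probably oligomer, grows as the excess of second end groups shrinks”.

The flask gives links 2.49%, rings 63.4% and isomer of the product 7.96%.

    first end groups + second end groups → links (k = 0.200 L mol⁻¹ h⁻¹)
    first end groups + second end groups → rings, rate k2*[first end groups] as long as [second end groups] is above zero (k = 0.180 h⁻¹)
    second end groups → decomposed reagent (k = 0.0670 h⁻¹)
    links ⇌ isomer of the product (K = 3.20, k = 0.0430 h⁻¹)

Outside those columns, at 15.0 d, stand 26.1% of the first end groups, beside 0% of the second and 0.0940 M of decomposed reagent. The neighbour with 0.61 M of first end groups and the same second charge has, by W, w = 0.214, so 0.297 M converts, 48.7% of its charge. At 15.0 d that neighbour holds 52.4% of its first end groups.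

(The data are calculated for substances that don't exist; noise was put on by code.)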